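**Plan**

1. Naming: flavone unit 1 = rings A/C/B (C2–C8a, C1'–C6'); flavone unit 2 = rings D/E/F (C2''–C8a'', C1'''–C6'''); ring G = the dihydropyran on ring B (O4', C4', C5', then benzylic Cα, Cβ and gem-dimethyl Cγ). Amentoflavone is the parent 3',8''-biapigenin.
2. Cuts: ring G at C5'–Cα and O4'–Cγ, back to a lone phenol and a C5 enal acetal, with a Cα=Cβ alkene as temporary oxidation level. Then the biaryl bond C3'–C8'' (Suzuki–Miyaura), then the pyranone rings C and E (chalcone oxidative cyclisation) back to one shared acetophenone.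
3. Forward: dibenzylated phloroacetophenone 2 gives ring E and then the C8'' iodide 7. The same ketone gives ring C on an iodo/MOM-oxy ring B, borylated to 13. Coupling makes the biaryl, MOM removal bares O4'–H, and ring G is closed last.
4. Enabling feature: in ring B, O4' has C3' bonded to C8'' of ring D and C1' bonded to C2 of ring C, so C5'–H is its only open ortho or para carbon. O4'–H is also the only free hydroxyl, so an ortho-quinone methide can arise only across O4'/C5'.
5. Helpers: five benzyl ethers (removed by hydrogenolysis), the MOM ether on O4' (removed before the key step) and the Cα=Cβ alkene (saturated in the same hydrogenation).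
6. Stereochemistry: the target has no stereocentre (Cγ is gem-dimethyl). E-chalcones form under thermodynamic control, and the racemic centres of the transient flavanones and acetals vanish on aromatisation.

Key step: step 11

Remark: the target SMILES defines no stereocentre and no axial descriptor, so the C3'–C8'' axis is left unassigned and all compounds are treated as achiral or racemic.

**Route**

Step 1
Reactants: 1 1-(2,4,6-trihydroxyphenyl)ethanone
Product: 2 1-[2,4-bis(benzyloxy)-6-hydroxyphenyl]ethanone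
Conditions: BnBr (2.1 equiv), K2CO3 (2.2 equiv), DMF, rt
Reagents that add atoms: benzyl bromide, BrCc1ccccc1
Why: Williamson etherification; the hydroxyl hydrogen-bonded to the acetyl carbonyl is the least nucleophilic and should stay free, so two equivalents of bromide cap only the other two oxygens.

Step 2
Reactants: 2 1-[2,4-bis(benzyloxy)-6-hydroxyphenyl]ethanone; 3 4-(benzyloxy)benzaldehyde
Product: 4 (E)-1-[2,4-bis(benzyloxy)-6-hydroxyphenyl]-3-[4-(benzyloxy)phenyl]prop-2-en-1-one
Conditions: KOH (50% aq.), EtOH/THF, rt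
Reagents that add atoms: none
Why: Claisen–Schmidt condensation of the methyl ketone enolate with a non-enolisable aldehyde; E1cB dehydration under thermodynamic control should give the E alkene.

Step 3
Reactants: 4 (E)-1-[2,4-bis(benzyloxy)-6-hydroxyphenyl]-3-[4-(benzyloxy)phenyl]prop-2-en-1-one
Product: 6 5,7-bis(benzyloxy)-2-[4-(benzyloxy)phenyl]-4H-chromen-4-one, via flavanone 5 (not isolated)
Conditions: I2 (10 mol%), DMSO, 130 °C
Reagents that add atoms: none
Why: Iodine-catalysed oxidative cyclisation of a 2'-hydroxychalcone: 6-endo oxa-Michael closure of ring E to flavanone 5, then α-iodination and loss of HI, with DMSO reoxidising HI to iodine.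

Step 4
Reactants: 6 5,7-bis(benzyloxy)-2-[4-(benzyloxy)phenyl]-4H-chromen-4-one
Product: 7 5,7-bis(benzyloxy)-2-[4-(benzyloxy)phenyl]-8-iodo-4H-chromen-4-one
Conditions: NIS (1.05 equiv), TFA (cat.), CH2Cl2, 0 °C to rt
Reagents that add atoms: N-iodosuccinimide, O=C1CCC(=O)N1I
Why: Electrophilic aromatic iodination of the ring activated by three oxygens; C8 (between O1 and one benzyloxy group) is less hindered than C6 (between two benzyloxy groups), the usual preference of 5,7-dialkoxyflavones.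

Step 5
Reactants: 8 4-hydroxy-3-iodobenzaldehyde
Product: 9 3-iodo-4-(methoxymethoxy)benzaldehyde
Conditions: MOMCl, iPr2NEt, CH2Cl2, 0 °C to rt
Reagents that add atoms: chloromethyl methyl ether, COCCl
Why: O-alkylation of the phenol to a MOM acetal, which keeps the aldehyde electrophilic in the basic condensation and marks this oxygen as different from the benzyl ethers.

Step 6
Reactants: 2 1-[2,4-bis(benzyloxy)-6-hydroxyphenyl]ethanone; 9 3-iodo-4-(methoxymethoxy)benzaldehyde
Product: 10 (E)-1-[2,4-bis(benzyloxy)-6-hydroxyphenyl]-3-[3-iodo-4-(methoxymethoxy)phenyl]prop-2-en-1-one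
Conditions: KOH (50% aq.), EtOH/THF, rt
Reagents that add atoms: none
Why: Claisen–Schmidt condensation as in step 2; the aryl iodide and the MOM acetal are inert to aqueous KOH and the E alkene forms under thermodynamic control.

Step 7
Reactants: 10 (E)-1-[2,4-bis(benzyloxy)-6-hydroxyphenyl]-3-[3-iodo-4-(methoxymethoxy)phenyl]prop-2-en-1-one
Product: 12 5,7-bis(benzyloxy)-2-[3-iodo-4-(methoxymethoxy)phenyl]-4H-chromen-4-one, via flavanone 11 (not isolated)
Conditions: I2 (5 mol%), DMSO, 120 °C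
Reagents that add atoms: none
Why: Iodine-catalysed oxidative cyclisation as in step 3, closing ring C; the low iodine loading keeps HI scarce, so the non-chelated MOM ether is expected to survive.

Step 8
Reactants: 12 5,7-bis(benzyloxy)-2-[3-iodo-4-(methoxymethoxy)phenyl]-4H-chromen-4-one
Product: 13 5,7-bis(benzyloxy)-2-[4-(methoxymethoxy)-3-(4,4,5,5-tetramethyl-1,3,2-dioxaborolan-2-yl)phenyl]-4H-chromen-4-one
Conditions: B2pin2, PdCl2(dppf) (5 mol%), KOAc, 1,4-dioxane, 90 °C
Reagents that add atoms: bis(pinacolato)diboron, CC1(C)OB(OC1(C)C)B1OC(C)(C)C(C)(C)O1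
Why: Miyaura borylation: oxidative addition of the C–I bond to zerovalent palladium, acetate-assisted transmetalation and reductive elimination; KOAc is too weak a base to start a Suzuki homocoupling.

Step 9
Reactants: 13 5,7-bis(benzyloxy)-2-[4-(methoxymethoxy)-3-(4,4,5,5-tetramethyl-1,3,2-dioxaborolan-2-yl)phenyl]-4H-chromen-4-one; 7 5,7-bis(benzyloxy)-2-[4-(benzyloxy)phenyl]-8-iodo-4H-chromen-4-one
Product: 14 5,7,5'',7'',4'''-penta-O-benzyl-4'-O-(methoxymethyl)amentoflavone
Conditions: Pd(OAc)2 (10 mol%), SPhos (20 mol%), K3PO4, toluene/H2O, degassed, 100 °C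
Reagents that add atoms: none
Why: Suzuki–Miyaura coupling of an 8-iodoflavone with a flavone-3'-boronate; the bulky electron-rich biarylphosphine should support oxidative addition at the flanked C8''–I bond and reductive elimination to the tri-ortho-substituted biaryl.

Step 10
Reactants: 14 5,7,5'',7'',4'''-penta-O-benzyl-4'-O-(methoxymethyl)amentoflavone
Product: 15 5,7,5'',7'',4'''-penta-O-benzylamentoflavone (free 4'-OH)
Conditions: HCl (1.25 M in MeOH), THF, 40 °C
Reagents that add atoms: none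
Why: Acid-catalysed acetal exchange (methanolysis of the MOM ether) frees O4'–H alone; aryl benzyl ethers are inert to dilute methanolic HCl.

Step 11
Reactants: 15 5,7,5'',7'',4'''-penta-O-benzylamentoflavone (free 4'-OH); 16 1,1-diethoxy-3-methylbut-2-ene
Product: 20 penta-O-benzyl 2,2-dimethyl-2H-chromene (ring G with a Cα=Cβ alkene fused at O4'/C5'), via mixed acetal 17 (not isolated), via ethoxyallyl phenol 18 (not isolated), via ortho-quinone methide 19 (not isolated)
Conditions: 16 (3 equiv), 3-picoline (0.5 equiv), p-xylene, 140 °C, EtOH distilled off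
Reagents that add atoms: none
Why: Phenol 15 exchanges one ethoxy group of 16 to give mixed acetal 17, which ionises on heating to a phenoxide/1-ethoxyallyl cation pair that collapses at C5' (C5'–Cα bond) to 18; loss of the second ethanol gives ortho-quinone methide 19, and closure of O4' onto Cγ rearomatises ring B. The closest known reaction type is the pyridine- or picoline-promoted chromenylation of phenols, para-acceptor phenols such as 4-cyanophenol included, with 3-methylbut-2-enal or its acetals, a formal [3+3] annulation. Ring G closes by a thermal disrotatory oxa-6π electrocyclisation of the 1-oxatriene O4'=C4'–C5'=Cα–Cβ=Cγ, not by an ionic 6-endo addition. No stereocentre is formed because Cγ carries two methyl groups, and the exocyclic alkene geometry of 19 needed for closure can equilibrate at this temperature. The step needs site selectivity for C5' over C6, C8, C6'' and ring F; this is secured because only O4'–H can enter the acetal exchange and form a quinone methide, C3' and C1' are substituted, and no free acid is present to release an unbound cation towards the benzyloxy rings.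

Step 12
Reactants: 20 penta-O-benzyl 2,2-dimethyl-2H-chromene (ring G with a Cα=Cβ alkene fused at O4'/C5')
Product: 21 8-[6-(5,7-dihydroxy-4-oxo-4H-chromen-2-yl)-2,2-dimethyl-3,4-dihydro-2H-chromen-8-yl]-5,7-dihydroxy-2-(4-hydroxyphenyl)-4H-chromen-4-one (target)
Conditions: H2 (1 atm), Pd/C (10 wt%), THF/MeOH, rt
Reagents that add atoms: none
Why: Heterogeneous hydrogenation cleaves the five benzylic C–O bonds and saturates the cis-disubstituted styrene-type Cα=Cβ alkene; the vinylogous-ester C2=C3 bonds of rings C and E are deactivated and should persist at 1 atm and rt.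

**Compound list**

1 | 1-(2,4,6-trihydroxyphenyl)ethanone | CC(=O)c1c(O)cc(O)cc1O | starting material
2 | 1-[2,4-bis(benzyloxy)-6-hydroxyphenyl]ethanone | CC(=O)c1c(O)cc(OCc2ccccc2)cc1OCc1ccccc1 | intermediate
3 | 4-(benzyloxy)benzaldehyde | O=Cc1ccc(OCc2ccccc2)cc1 | starting material
4 | (E)-1-[2,4-bis(benzyloxy)-6-hydroxyphenyl]-3-[4-(benzyloxy)phenyl]prop-2-en-1-one | O=C(/C=C/c1ccc(OCc2ccccc2)cc1)c1c(O)cc(OCc2ccccc2)cc1OCc1ccccc1 | intermediate
5 | racemic 5,7-bis(benzyloxy)-2-[4-(benzyloxy)phenyl]chroman-4-one | O=C1CC(c2ccc(OCc3ccccc3)cc2)Oc2cc(OCc3ccccc3)cc(OCc3ccccc3)c21 | intermediate (not isolated)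
6 | 5,7-bis(benzyloxy)-2-[4-(benzyloxy)phenyl]-4H-chromen-4-one | O=c1cc(-c2ccc(OCc3ccccc3)cc2)oc2cc(OCc3ccccc3)cc(OCc3ccccc3)c12 | intermediate
7 | 5,7-bis(benzyloxy)-2-[4-(benzyloxy)phenyl]-8-iodo-4H-chromen-4-one | O=c1cc(-c2ccc(OCc3ccccc3)cc2)oc2c(I)c(OCc3ccccc3)cc(OCc3ccccc3)c12 | intermediate
8 | 4-hydroxy-3-iodobenzaldehyde | O=Cc1ccc(O)c(I)c1 | starting material
9 | 3-iodo-4-(methoxymethoxy)benzaldehyde | COCOc1ccc(C=O)cc1I | intermediate
10 | (E)-1-[2,4-bis(benzyloxy)-6-hydroxyphenyl]-3-[3-iodo-4-(methoxymethoxy)phenyl]prop-2-en-1-one | O=C(/C=C/c1ccc(OCOC)c(I)c1)c1c(O)cc(OCc2ccccc2)cc1OCc1ccccc1 | intermediate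
11 | racemic 5,7-bis(benzyloxy)-2-[3-iodo-4-(methoxymethoxy)phenyl]chroman-4-one | O=C1CC(c2ccc(OCOC)c(I)c2)Oc2cc(OCc3ccccc3)cc(OCc3ccccc3)c21 | intermediate (not isolated)
12 | 5,7-bis(benzyloxy)-2-[3-iodo-4-(methoxymethoxy)phenyl]-4H-chromen-4-one | COCOc1ccc(-c2cc(=O)c3c(OCc4ccccc4)cc(OCc4ccccc4)cc3o2)cc1I | intermediate
13 | 5,7-bis(benzyloxy)-2-[4-(methoxymethoxy)-3-(4,4,5,5-tetramethyl-1,3,2-dioxaborolan-2-yl)phenyl]-4H-chromen-4-one | COCOc1ccc(-c2cc(=O)c3c(OCc4ccccc4)cc(OCc4ccccc4)cc3o2)cc1B1OC(C)(C)C(C)(C)O1 | intermediate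
14 | 8-{5-[5,7-bis(benzyloxy)-4-oxo-4H-chromen-2-yl]-2-(methoxymethoxy)phenyl}-5,7-bis(benzyloxy)-2-[4-(benzyloxy)phenyl]-4H-chromen-4-one | COCOc1ccc(-c2cc(=O)c3c(OCc4ccccc4)cc(OCc4ccccc4)cc3o2)cc1-c1c(OCc2ccccc2)cc(OCc2ccccc2)c2c(=O)cc(-c3ccc(OCc4ccccc4)cc3)oc12 | intermediate
15 | 8-{5-[5,7-bis(benzyloxy)-4-oxo-4H-chromen-2-yl]-2-hydroxyphenyl}-5,7-bis(benzyloxy)-2-[4-(benzyloxy)phenyl]-4H-chromen-4-one | Oc1ccc(-c2cc(=O)c3c(OCc4ccccc4)cc(OCc4ccccc4)cc3o2)cc1-c1c(OCc2ccccc2)cc(OCc2ccccc2)c2c(=O)cc(-c3ccc(OCc4ccccc4)cc3)oc12 | intermediate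
16 | 1,1-diethoxy-3-methylbut-2-ene | CCOC(OCC)C=C(C)C | starting material
17 | racemic O4'-(1-ethoxy-3-methylbut-2-en-1-yl) ether of 15 (mixed aryl ethyl acetal) | CCOC(C=C(C)C)Oc1ccc(-c2cc(=O)c3c(OCc4ccccc4)cc(OCc4ccccc4)cc3o2)cc1-c1c(OCc2ccccc2)cc(OCc2ccccc2)c2c(=O)cc(-c3ccc(OCc4ccccc4)cc3)oc12 | intermediate (not isolated)
18 | racemic C5'-(1-ethoxy-3-methylbut-2-en-1-yl) derivative of phenol 15 | CCOC(C=C(C)C)c1cc(-c2cc(=O)c3c(OCc4ccccc4)cc(OCc4ccccc4)cc3o2)cc(-c2c(OCc3ccccc3)cc(OCc3ccccc3)c3c(=O)cc(-c4ccc(OCc5ccccc5)cc4)oc23)c1O | intermediate (not isolated)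
19 | ortho-quinone methide of ring B: C4'=O, exocyclic C5'=Cα–Cβ=Cγ(CH3)2, dimethylvinyl group cis to C4' | CC(C)=C/C=C1/C=C(-c2cc(=O)c3c(OCc4ccccc4)cc(OCc4ccccc4)cc3o2)C=C(-c2c(OCc3ccccc3)cc(OCc3ccccc3)c3c(=O)cc(-c4ccc(OCc5ccccc5)cc4)oc23)C1=O | intermediate (not isolated)
20 | 8-{6-[5,7-bis(benzyloxy)-4-oxo-4H-chromen-2-yl]-2,2-dimethyl-2H-chromen-8-yl}-5,7-bis(benzyloxy)-2-[4-(benzyloxy)phenyl]-4H-chromen-4-one | CC1(C)C=Cc2cc(-c3cc(=O)c4c(OCc5ccccc5)cc(OCc5ccccc5)cc4o3)cc(-c3c(OCc4ccccc4)cc(OCc4ccccc4)c4c(=O)cc(-c5ccc(OCc6ccccc6)cc5)oc34)c2O1 | intermediate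
21 | 8-[6-(5,7-dihydroxy-4-oxo-4H-chromen-2-yl)-2,2-dimethyl-3,4-dihydro-2H-chromen-8-yl]-5,7-dihydroxy-2-(4-hydroxyphenyl)-4H-chromen-4-one | CC1(C)CCc2cc(-c3cc(=O)c4c(O)cc(O)cc4o3)cc(-c3c(O)cc(O)c4c(=O)cc(-c5ccc(O)cc5)oc34)c2O1 | target

**Count**

Total steps: 12. Longest linear sequence: 8 steps (steps 1, 6, 7, 8, 9, 10, 11, 12).

**Steps most likely to fail**

Step 11. The C5'–Cα bond has to form ortho to an electron-poor, hindered phenoxide. The reaction may stall at the mixed acetal while the acetal reagent decomposes thermally, or the allyl cation may escape the ion pair and alkylate a benzyloxy ring. The fallback sets out from 15 and splits the event into two known operations. O-alkylation with 3-chloro-3-methylbut-1-yne (K2CO3, KI, CuI cat., acetone, reflux) should give the 1,1-dimethylpropargyl aryl ether F1. Heating F1 in N,N-diethylaniline at 190 °C should start an aromatic Claisen rearrangement, which can only reach C5', giving the ortho-allenylphenol F2. A 1,5-hydrogen shift then leads to the same quinone methide 19, which closes to chromene 20, where the route is rejoined.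

Step 9. Oxidative addition and transmetalation at the doubly flanked C8''–I bond may be slow, so that protodeboronation of the valuable boronate 13 and hydrodeiodination of 7 win. The fallback sets out from 9 and 7 and forms the biaryl bond with a small, cheap boron partner that can be used in large excess. Miyaura borylation of 9 (B2pin2, PdCl2(dppf), KOAc, dioxane) should give the benzaldehyde boronate F3. Suzuki–Miyaura coupling of F3 with 7 should give the biaryl aldehyde F4. Claisen–Schmidt condensation of F4 with ketone 2 (Ba(OH)2, MeOH, 40 °C, mild enough for ring E) should give the chalcone F5. Iodine-catalysed oxidative cyclisation in DMSO, through the flavanone F6, then builds ring C and returns to 14.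

Step 4. Regiocontrol between C8 and C6 may be incomplete, and over-iodination is possible. The fallback sets out from 2 and places the iodine before ring E exists. Iodination of 2 with NIS in DMF, ortho to the free chelated hydroxyl, should give the iodoacetophenone F7, and any positional isomer can be removed at this small-molecule stage. Claisen–Schmidt condensation of F7 with 3 should give the iodochalcone F8. Oxidative cyclisation (I2 cat., DMSO), through the iodoflavanone F9, returns to 7, with the iodine fixed next to the oxygen that becomes O1.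

**Further compounds**

F1 | step 11 | 1,1-dimethylpropargyl ether of phenol 15 at O4' | C#CC(C)(C)Oc1ccc(-c2cc(=O)c3c(OCc4ccccc4)cc(OCc4ccccc4)cc3o2)cc1-c1c(OCc2ccccc2)cc(OCc2ccccc2)c2c(=O)cc(-c3ccc(OCc4ccccc4)cc3)oc12
F2 | step 11 | C5'-(3-methylbuta-1,2-dien-1-yl) derivative of phenol 15 (not isolated) | CC(C)=C=Cc1cc(-c2cc(=O)c3c(OCc4ccccc4)cc(OCc4ccccc4)cc3o2)cc(-c2c(OCc3ccccc3)cc(OCc3ccccc3)c3c(=O)cc(-c4ccc(OCc5ccccc5)cc4)oc23)c1O
F3 | step 9 | 4-(methoxymethoxy)-3-(4,4,5,5-tetramethyl-1,3,2-dioxaborolan-2-yl)benzaldehyde | COCOc1ccc(C=O)cc1B1OC(C)(C)C(C)(C)O1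
F4 | step 9 | 3-{5,7-bis(benzyloxy)-2-[4-(benzyloxy)phenyl]-4-oxo-4H-chromen-8-yl}-4-(methoxymethoxy)benzaldehyde | COCOc1ccc(C=O)cc1-c1c(OCc2ccccc2)cc(OCc2ccccc2)c2c(=O)cc(-c3ccc(OCc4ccccc4)cc3)oc12
F5 | step 9 | (E)-chalcone from F4 and 2 | COCOc1ccc(/C=C/C(=O)c2c(O)cc(OCc3ccccc3)cc2OCc2ccccc2)cc1-c1c(OCc2ccccc2)cc(OCc2ccccc2)c2c(=O)cc(-c3ccc(OCc4ccccc4)cc3)oc12
F6 | step 9 | racemic flavanone from F5 (not isolated) | COCOc1ccc(C2CC(=O)c3c(OCc4ccccc4)cc(OCc4ccccc4)cc3O2)cc1-c1c(OCc2ccccc2)cc(OCc2ccccc2)c2c(=O)cc(-c3ccc(OCc4ccccc4)cc3)oc12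
F7 | step 4 | 1-[4,6-bis(benzyloxy)-2-hydroxy-3-iodophenyl]ethanone | CC(=O)c1c(O)c(I)c(OCc2ccccc2)cc1OCc1ccccc1
F8 | step 4 | (E)-1-[4,6-bis(benzyloxy)-2-hydroxy-3-iodophenyl]-3-[4-(benzyloxy)phenyl]prop-2-en-1-one | O=C(/C=C/c1ccc(OCc2ccccc2)cc1)c1c(O)c(I)c(OCc2ccccc2)cc1OCc1ccccc1
F9 | step 4 | racemic 5,7-bis(benzyloxy)-2-[4-(benzyloxy)phenyl]-8-iodochroman-4-one (not isolated) | O=C1CC(c2ccc(OCc3ccccc3)cc2)Oc2c(I)c(OCc3ccccc3)cc(OCc3ccccc3)c21
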